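**Retrosynthetic overview**
1. 13 ⇒ 9 + 12: the C5–O aryl ether is made last, by anti opening of diol-epoxide 9 at C5 with the 6-oxygen of the catecholate of 12 (sets C5, no protecting groups).
2. 9 ⇒ 8: the oxirane is closed on C5=C6 of trans-dihydrodiol 8 by 7-OH-directed epoxidation (C5/C6 set from C7).
3. 8 ⇒ 5 ⇒ 4: the aromatic A ring of catechol-chromone 4 is de-aromatised through o-quinone 5 and a catalyst-controlled double carbonyl reduction (C7/C8, the only source of absolute configuration).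
4. 4 and 12 ⇒ 1 or 10 + 2: each γ-pyrone is closed by cyclodehydration of a 1-(2-hydroxyaryl)-5-phenylpentane-1,3-dione (3, 11).
5. Ring order: pyrone of the tetrahydro half (step 1) → oxirane (step 4); pyrone of the aromatic half (step 5); both carbocycles come from the acetophenones; the halves are joined in step 6.

Assumption 1: salts formed by simple deprotonation of a numbered compound in the flask (lithium polyanions of 1, 3, 10, 11; disodium salt of 12; product alkoxides) are treated as that compound and get no number.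
Assumption 2: the sense of induction in step 3 follows the usual CBS model with the outer sp2 flank as the large group; if the measured sign is opposite, the (S)-catalyst is used with no other change.

**Step 1**
Reactants: 1 1-(2,3,4-trihydroxyphenyl)ethan-1-one; 2 3-phenylpropanoyl chloride
Product: 4 7,8-dihydroxy-2-(2-phenylethyl)-4H-chromen-4-one, via trihydroxyphenyl pentanedione 3 (not isolated)
Conditions: LiHMDS (4.1 equiv), THF, −78 → −10 °C, Ar; 2 (1.0 equiv), −78 °C → rt; 1 M HCl; crude 3, AcOH, cat. H2SO4, 95 °C, 1 h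
Reagents that add atoms: none
Why: Crossed Claisen C-acylation of the lithium enolate of the tetralithiated acetophenone (the most nucleophilic site; any phenolic ester is cleaved in the acid stage) gives the polyketide-type 1,3-diketone, whose 2'-OH adds to the distal carbonyl and loses water (acid-catalysed cyclodehydration) to close the γ-pyrone; no stereocentre is formed.

**Step 2**
Reactants: 4 7,8-dihydroxy-2-(2-phenylethyl)-4H-chromen-4-one
Product: 5 2-(2-phenylethyl)-4H-chromene-4,7,8-trione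
Conditions: Ag2O (3 equiv), Na2SO4, dry CH2Cl2/THF, 0 °C, dark, 20 min; filter (Celite), evaporate cold, use at once
Reagents that add atoms: none
Why: Ag(I) oxide dehydrogenation of a catechol to its o-quinone under neutral anhydrous conditions de-aromatises the A ring without touching the pyrone or the phenethyl chain; no stereocentre is formed.

**Step 3**
Reactants: 5 2-(2-phenylethyl)-4H-chromene-4,7,8-trione
Product: 8 (7R,8S)-7,8-dihydroxy-2-(2-phenylethyl)-7,8-dihydro-4H-chromen-4-one, via 8-boryloxy 7-ketone 6 (not isolated), via bis-catecholboryl ether 7 (not isolated)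
Conditions: (R)-Me-CBS (0.5 equiv), catecholborane (2.5 equiv), CH2Cl2/toluene, −78 °C, 6 h; MeOH, then pH 7 phosphate buffer, 0 °C; recryst. to raise ee
Reagents that add atoms: none
Why: Proposed new method: oxazaborolidine-activated catecholborane should transfer hydride 1,2 first to the more electrophilic C8 carbonyl and then to C7, each on the face set by the (R)-catalyst, and give the trans (7R,8S) bis-boronate (mismatched material ends as separable cis diol), while the neutral O-boryl ketol formed without base is slow to enolise to the catechol; the closest known reactions are the CBS reduction of benzil and cyclic ene-diones to C2-type diols and the LiAlH4 or NaBH4/O2 reduction of non-K-region o-quinones to trans-dihydrodiols.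

**Step 4**
Reactants: 8 (7R,8S)-7,8-dihydroxy-2-(2-phenylethyl)-7,8-dihydro-4H-chromen-4-one
Product: 9 (1aS,2S,3S,7bR)-2,3-dihydroxy-5-(2-phenylethyl)-1a,2,3,7b-tetrahydro-7H-oxireno[f]chromen-7-one
Conditions: mCPBA (5 equiv), dry THF, 0 °C → rt, 2 h; cold aq. NaHCO3 wash; use at once
Reagents that add atoms: mCPBA (3-chloroperoxybenzoic acid), OOC(=O)c1cccc(Cl)c1
Why: Hydroxyl-directed (Henbest) peracid epoxidation, the known behaviour of arene trans-dihydrodiols, in which the allylic 7-OH hydrogen-bonds the peracid and delivers oxygen to its own face of the only electron-rich alkene (C5=C6), so the oxirane forms cis to 7-OH and trans to 8-OH and fixes C5 (R) and C6 (S), the push-pull pyrone double bonds being inert to mCPBA.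

**Step 5**
Reactants: 10 1-(2,4,5-trihydroxyphenyl)ethan-1-one; 2 3-phenylpropanoyl chloride
Product: 12 6,7-dihydroxy-2-(2-phenylethyl)-4H-chromen-4-one, via trihydroxyphenyl pentanedione 11 (not isolated)
Conditions: LiHMDS (4.1 equiv), THF, −78 → −10 °C, Ar; 2 (1.0 equiv), −78 °C → rt; 1 M HCl; crude 11, AcOH, cat. H2SO4, 95 °C, 1 h
Reagents that add atoms: none
Why: Same crossed Claisen C-acylation of the polyanion enolate followed by acid-catalysed cyclodehydration of the 1,3-diketone through its 2'-OH, giving the second γ-pyrone; no stereocentre is formed.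

**Step 6**
Reactants: 9 (1aS,2S,3S,7bR)-2,3-dihydroxy-5-(2-phenylethyl)-1a,2,3,7b-tetrahydro-7H-oxireno[f]chromen-7-one; 12 6,7-dihydroxy-2-(2-phenylethyl)-4H-chromen-4-one
Product: 13 7-hydroxy-2-(2-phenylethyl)-6-{[(5S,6S,7R,8S)-6,7,8-trihydroxy-4-oxo-2-(2-phenylethyl)-5,6,7,8-tetrahydro-4H-chromen-5-yl]oxy}-4H-chromen-4-one
Conditions: 12 (1.5 equiv), NaH (3.0 equiv), DMSO, rt, 30 min, Ar; 9 (1.0 equiv), rt, 12 h; AcOH (3 equiv), 0 °C; reversed-phase chromatography
Reagents that add atoms: none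
Why: Intermolecular SN2 opening of the oxirane at C5, the carbon activated by O1 through the C4a=C8a bond (vinylogous benzylic position, trans-diaxial attack as with other anti diol-epoxides), by the catecholate dianion, whose O6 oxide is the more basic and nucleophilic because the O7 oxide is delocalised into the pyrone carbonyl (the dianion effect that directs alkylation of 3,4-dihydroxybenzaldehyde to O3), inverts C5 to S and leaves C6, C7 and C8 untouched.

**Compound list**
1 | 1-(2,3,4-trihydroxyphenyl)ethan-1-one (gallacetophenone) | CC(=O)c1ccc(O)c(O)c1O | starting material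
2 | 3-phenylpropanoyl chloride | O=C(Cl)CCc1ccccc1 | starting material
3 | 1-(2,3,4-trihydroxyphenyl)-5-phenylpentane-1,3-dione | O=C(CC(=O)CCc1ccccc1)c1ccc(O)c(O)c1O | intermediate
4 | 7,8-dihydroxy-2-(2-phenylethyl)-4H-chromen-4-one | O=c1cc(CCc2ccccc2)oc2c(O)c(O)ccc12 | intermediate
5 | 2-(2-phenylethyl)-4H-chromene-4,7,8-trione (o-quinone) | O=C1C=Cc2c(oc(CCc3ccccc3)cc2=O)C1=O | intermediate
6 | (8R)-8-(1,3,2-benzodioxaborol-2-yloxy)-2-(2-phenylethyl)-4H-chromene-4,7(8H)-dione (same spatial sense at C8 as in 8) | O=c1cc(CCc2ccccc2)oc2c1C=CC(=O)[C@@H]2OB3Oc4ccccc4O3 | intermediate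
7 | (7R,8S)-7,8-bis(1,3,2-benzodioxaborol-2-yloxy)-2-(2-phenylethyl)-7,8-dihydro-4H-chromen-4-one (trans) | O=c1cc(CCc2ccccc2)oc2c1C=C[C@@H](OB3Oc4ccccc4O3)[C@@H]2OB5Oc6ccccc6O5 | intermediate
8 | (7R,8S)-7,8-dihydroxy-2-(2-phenylethyl)-7,8-dihydro-4H-chromen-4-one (trans-diol) | O=c1cc(CCc2ccccc2)oc2c1C=C[C@@H](O)[C@@H]2O | intermediate
9 | (1aS,2S,3S,7bR)-2,3-dihydroxy-5-(2-phenylethyl)-1a,2,3,7b-tetrahydro-7H-oxireno[f]chromen-7-one, i.e. the (5R,6S,7S,8S)-5,6-epoxy-7,8-diol, oxirane cis to 7-OH and trans to 8-OH | O=c1cc(CCc2ccccc2)oc2c1[C@H]3O[C@H]3[C@@H](O)[C@@H]2O | intermediate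
10 | 1-(2,4,5-trihydroxyphenyl)ethan-1-one | CC(=O)c1cc(O)c(O)cc1O | starting material
11 | 1-(2,4,5-trihydroxyphenyl)-5-phenylpentane-1,3-dione | O=C(CC(=O)CCc1ccccc1)c1cc(O)c(O)cc1O | intermediate
12 | 6,7-dihydroxy-2-(2-phenylethyl)-4H-chromen-4-one | O=c1cc(CCc2ccccc2)oc2cc(O)c(O)cc12 | intermediate
13 | 7-hydroxy-2-(2-phenylethyl)-6-{[(5S,6S,7R,8S)-6,7,8-trihydroxy-4-oxo-2-(2-phenylethyl)-5,6,7,8-tetrahydro-4H-chromen-5-yl]oxy}-4H-chromen-4-one (5-OAr and 8-OH on one face, 6-OH and 7-OH on the other) | O=c1cc(CCc2ccccc2)oc2c1[C@H](Oc1cc3c(=O)cc(CCc4ccccc4)oc3cc1O)[C@@H](O)[C@@H](O)[C@@H]2O | target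

**Total step count:** 6. **Longest linear sequence:** 5 (steps 1, 2, 3, 4, 6).

**Three steps most likely to fail**

Step 3 (unprecedented asymmetric reduction of an o-quinone; tautomerisation to catechol 4, cis diol or low ee are possible). The fallback sets out from 5 and comes back at 8. Compound 5 is reduced with NaBH4 in EtOH under a stream of O2, so that any catechol 4 formed is re-oxidised to 5 in the flask, giving the racemic diol rac-(7R,8S)-7,8-dihydroxy-2-(2-phenylethyl)-7,8-dihydro-4H-chromen-4-one F1. Acylation with (−)-menthyloxyacetyl chloride and pyridine gives two diastereomeric bis-esters, (7R,8S)-4-oxo-2-(2-phenylethyl)-7,8-dihydro-4H-chromene-7,8-diyl bis{[(1R,2S,5R)-menthyl]oxyacetate} F2 and (7S,8R)-4-oxo-2-(2-phenylethyl)-7,8-dihydro-4H-chromene-7,8-diyl bis{[(1R,2S,5R)-menthyl]oxyacetate} F3. These are separated by crystallisation or preparative HPLC, and NaOMe in MeOH at 0 °C releases 8 from F2.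

Step 6 (O6 versus O7 selectivity of the unprotected catechol, and base sensitivity of 9). The fallback sets out from 12 and comes back at 13. The more acidic 7-OH of 12 is allylated selectively (allyl bromide 1.05 equiv, K2CO3 1.1 equiv, DMF, rt) to 6-hydroxy-2-(2-phenylethyl)-7-(prop-2-en-1-yloxy)-4H-chromen-4-one F4. Its single phenoxide (Cs2CO3, DMF, 40 °C) opens 9 at C5 to give 2-(2-phenylethyl)-7-(prop-2-en-1-yloxy)-6-{[(5S,6S,7R,8S)-6,7,8-trihydroxy-4-oxo-2-(2-phenylethyl)-5,6,7,8-tetrahydro-4H-chromen-5-yl]oxy}-4H-chromen-4-one F5. Pd(PPh3)4 and morpholine in THF at rt then remove the allyl group to give 13.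

Step 1 (C-acylation of an unprotected, air-sensitive polyanion with an enolisable acyl chloride). The fallback sets out from 1 and comes back at 4. Compound 1 is methylated at the two non-chelated hydroxyls (Me2SO4 2.1 equiv, K2CO3, acetone, reflux) to 1-(2-hydroxy-3,4-dimethoxyphenyl)ethan-1-one F6. LiHMDS (3 equiv) and 2 give 1-(2-hydroxy-3,4-dimethoxyphenyl)-5-phenylpentane-1,3-dione F7, which is cyclised (AcOH, cat. H2SO4, 95 °C) to 7,8-dimethoxy-2-(2-phenylethyl)-4H-chromen-4-one F8. BBr3 in CH2Cl2 (−78 °C → rt) then gives 4.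

**Further compounds**
F1 | step 3 | rac-(7R,8S)-7,8-dihydroxy-2-(2-phenylethyl)-7,8-dihydro-4H-chromen-4-one (racemate, both enantiomers written) | O=c1cc(CCc2ccccc2)oc2c1C=C[C@@H](O)[C@@H]2O.O=c1cc(CCc2ccccc2)oc2c1C=C[C@H](O)[C@H]2O
F2 | step 3 | (7R,8S)-4-oxo-2-(2-phenylethyl)-7,8-dihydro-4H-chromene-7,8-diyl bis{[(1R,2S,5R)-menthyl]oxyacetate} | O=c1cc(CCc2ccccc2)oc2c1C=C[C@@H](OC(=O)CO[C@@H]3C[C@H](C)CC[C@H]3C(C)C)[C@@H]2OC(=O)CO[C@@H]4C[C@H](C)CC[C@H]4C(C)C
F3 | step 3 | (7S,8R)-4-oxo-2-(2-phenylethyl)-7,8-dihydro-4H-chromene-7,8-diyl bis{[(1R,2S,5R)-menthyl]oxyacetate} | O=c1cc(CCc2ccccc2)oc2c1C=C[C@H](OC(=O)CO[C@@H]3C[C@H](C)CC[C@H]3C(C)C)[C@H]2OC(=O)CO[C@@H]4C[C@H](C)CC[C@H]4C(C)C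
F4 | step 6 | 6-hydroxy-2-(2-phenylethyl)-7-(prop-2-en-1-yloxy)-4H-chromen-4-one | O=c1cc(CCc2ccccc2)oc2cc(OCC=C)c(O)cc12
F5 | step 6 | 2-(2-phenylethyl)-7-(prop-2-en-1-yloxy)-6-{[(5S,6S,7R,8S)-6,7,8-trihydroxy-4-oxo-2-(2-phenylethyl)-5,6,7,8-tetrahydro-4H-chromen-5-yl]oxy}-4H-chromen-4-one | O=c1cc(CCc2ccccc2)oc2c1[C@H](Oc1cc3c(=O)cc(CCc4ccccc4)oc3cc1OCC=C)[C@@H](O)[C@@H](O)[C@@H]2O
F6 | step 1 | 1-(2-hydroxy-3,4-dimethoxyphenyl)ethan-1-one | CC(=O)c1ccc(OC)c(OC)c1O
F7 | step 1 | 1-(2-hydroxy-3,4-dimethoxyphenyl)-5-phenylpentane-1,3-dione | O=C(CC(=O)CCc1ccccc1)c1ccc(OC)c(OC)c1O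
F8 | step 1 | 7,8-dimethoxy-2-(2-phenylethyl)-4H-chromen-4-one | COc1ccc2c(=O)cc(CCc3ccccc3)oc2c1OC
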